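The earlier runs and the new flask are calculated for substances that don't exist; noise was put on by code.

**Per minute.** Per minute, at a fixed temperature, a first-order loss takes a fixed fraction of the E standing, so the integrated rate leaves a fraction exp(−kt) of the charge. A second-order loss integrates differently: the reciprocal of that fraction, less one, grows in proportion to time. The flasks, the readings and the questions are these.

| flask | E | temperature | remark | time |
|---|---|---|---|---|
| zeta | 2.5 mM | 45 °C | run made earlier |  |
| gamma | 10 mM | 60 °C | run made earlier |  |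
| grey | 5.0 mM |  | at 50 °C until 25 s, from then on at 70 °C | 2.0 min |
| blue | 5.0 mM | 70 °C |  | 2.0 min |
| red | 5.0 mM | 50 °C |  | 2.0 min |

- zeta (time / min: Q / %, E / %): 1.33: 85.9, 5.8; 3.00: 90.6, 0; 5.00: 90.9, 0
- gamma (time / min: Q / %, E / %): 0.333: 89.2, 2.9; 0.833: 91.0, 0; 1.50: 91.5, 0; 2.50: 91.1, 0.3

(scatter of a reading: 0.3 percentage points)

- the analysis behind the earlier runs scatters by 0.3 percentage points, standard deviation

* the best flask by amount of Q, in percent of the E charged; "all alike" if 1.5 percentage points covers them all (grey / blue / red / all alike)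
* amount of Q at the end, in percent of the E charged, grey
* amount of Q at the end, in percent of the E charged, blue
* amount of Q at the end, in percent of the E charged, red

**First way.** The zeta run read 5.8 % of E at 1.33 min. First order turns this into k = 2.14 min⁻¹, and that k leaves 0.162 % at 3.00 min.

**Second way.** The same zeta reading, put through the second-order law, leaves 2.66 % at that time, which is more than the first way gives. The reading there is 0 % with a scatter of 0.3 percentage points, so the second way cheats and first order is kept.

**Own reckoning.** The gamma run gives k = 10.6 min⁻¹, and the pair of readings gives an activation energy, itself a reading with their scatter, of 94.2 kJ mol⁻¹. At 50 °C k is then 3.71 min⁻¹. Red thus has 7.43 as its exposure, the rate constant times the time, and E left is exp(−exposure), here 0.0595 %. For a first-order loss, exposures add across a temperature change. With k = 28.6 min⁻¹ at 70 °C, blue has 57.3 and grey has 46.9. The zeta run's first reading puts Q at 91.2 % of the E consumed, its selectivity, so red should hold 91.1 % of Q.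

**The forecast.** The forecast gives 90.9 % for grey, 90.8 % for blue, 90.5 % for red, and all alike, holding that “Blue and grey finish fully”. Its red stands below the reckoning above.

**The result.** Grey gives 90.8 %, blue 90.8 %, red 91.0 %: all alike.

    E → Q (k = 0.467 s⁻¹, Ea = 96.0 kJ mol⁻¹)
    E → D (k = 0.0151 s⁻¹, Ea = 84.0 kJ mol⁻¹)
    D ⇌ J (K = 1.50, k = 0.214 s⁻¹, Ea = 84.0 kJ mol⁻¹, ΔH = 4.00 kJ mol⁻¹)
    D ⇌ Z (K = 0.800, k = 0.0243 s⁻¹, Ea = 101 kJ mol⁻¹, ΔH = −61.0 kJ mol⁻¹)
    J ⇌ G (K = 2.84, k = 0.0482 s⁻¹, Ea = 94.0 kJ mol⁻¹, ΔH = −68.0 kJ mol⁻¹)
    J ⇌ X (K = 0.550, k = 0.00446 s⁻¹, Ea = 107 kJ mol⁻¹, ΔH = −22.0 kJ mol⁻¹)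
    E → J (k = 0.0307 s⁻¹, Ea = 103 kJ mol⁻¹)
    Q → L (k = 2.64 × 10⁻⁵ s⁻¹, Ea = 105 kJ mol⁻¹)
    (constants at 70 °C)

**What counted.** Red's exposure promised 0.0595 % of E, and red holds 0.047 %. That number speaks of E, not of the Q short of the charge: blue stands at 90.8 % of Q and without the reaction of E to J at 96.6 %, so that reaction is the main reason for blue's shortfall, 63 % of what is missing.

**A colder neighbour.** Red's neighbour at 35 °C has an exposure of 1.35, which leaves 26.0 % of E and gives 67.5 % of Q. That neighbour computes to 25.9 % of E and 67.3 % of Q.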